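All constants belong to no real substance.

Take the three set-ups below and ask which one ends with the most single ring.

all flasks: protic impurity 5.00 mM

| charge | starting material | time | remark |
|---|---|---|---|
| spring | 10 mM | 1.0 h | everything together in a closed stirred flask, run for 1.0 h |
| winter | 10 mM (fed, over 0.500 h) | 1.0 h | all but starting material at the start; starting material goes in evenly over 0.500 h, the run ends at 1.0 h |
| dusk | 10 mM |  | a single well-mixed tank run continuously and read at steady state, 1.0 h in it on average |

* the set-up with the highest amount of single ring at the outlet or at the end, in percent of the starting material put in ("none" if the first two lie within 2 percentage points) (spring / winter / dusk / none)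
* amount of single ring at the outlet or at the end, in percent of the starting material put in, spring
* amount of single ring at the outlet or at the end, in percent of the starting material put in, winter
* amount of single ring at the outlet or at the end, in percent of the starting material put in, dusk

- a species is counted by the starting material in it: one open dimer or ring dimer counts as two
- a species is counted by the starting material in it: one open trimer counts as three
- for a step with 2 of a species take k times the square, and two of it per event
- the stated concentrations are those of everything mixed, before any reaction; amounts are the same in each set-up
- the feed brings no volume worth counting
- run time (spring): 1.0 h

    starting material → single ring (k1 = 0.665 min⁻¹)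
    open dimer → ring dimer (k2 = 0.0500 min⁻¹)
    starting material + open dimer → open trimer (k3 = 101 M⁻¹ min⁻¹)
    starting material + protic impurity → quenched substrate (k4 = 4.26 M⁻¹ min⁻¹)
    2 starting material → open dimer (k5 = 128 M⁻¹ min⁻¹)
    starting material ⇌ dormant form (K6 = 2.7, k6 = 0.0544 min⁻¹)
    single ring ⇌ isomer of the product (K7 = 1.9, k7 = 0.0174 min⁻¹)

1. I compare two rates at one moment. The ring-closure constant over twice the dimer constant gives 2.60 mM. This is the crossover concentration, the [starting material] at which ring closure and the dimer step use it equally fast. At any moment, closure over dimer step (a selectivity factor) is crossover over [starting material].

2. In spring the ratio starts at 0.260 and rises as [starting material] falls. Summing it down from the charge gives crossover over charge, times ln(1 + charge over crossover): 41.0 % to the ring. But open dimer also takes starting material, its constant being 0.395 times twice the dimer constant, so this spring share runs high. I can't sum that by hand. The protic impurity is a pseudo-first-order drain of 0.0213 min⁻¹, far slower than closure, so I drop it.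

3. But the ring doesn't stay: it equilibrates with its isomer at 0.0266 min⁻¹, towards a ring share of 34.5 %. In spring the first lifetime of the starting material, at the charge, is about 0.310 min, much less than the run, so I let the ring age the full time and reckon that 47.8 % of it stays. That makes 19.6 % for spring.

4. The sum does not fit winter. Closure's time, 1.50 min, is short against the feed, so while the winter feed runs I put [starting material] where closure and the dimer step together use what comes in, at 0.430 mM. The part of the winter charge that closes to the ring is then crossover over crossover plus level, 85.8 %. Averaging the drain to the isomer over the ages of the winter ring gives 54.8 % kept, so 47.1 % for winter.

5. In dusk, adding washout to the same balance gives 0.225 mM, and 89.9 % goes to ring or isomer. Of that, I reckon 59.7 % leaves the dusk tank as ring, so 53.7 % for dusk. I commit to dusk.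

6. The forecast also picks dusk, with 18 % in spring, 44 % in winter and 50 % in dusk, each below mine. Its ground: “Keeping the starting material dilute favours first-order ring closure over second-order dimerisation”.

7. The simulation gives dusk as best, with 17.8 % in spring, 45.5 % in winter and 50.5 % in dusk. In the dusk tank [starting material] reads 0.212 mM, far below the crossover, which puts closure at 12.3 times the dimer step, against 0.260 times at the start in spring. A neighbour of spring charged with 2.5 mM starts near the crossover: steps 2 and 3 give it 33.5 %, and that flask ends with 32.6 % of single ring.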